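**Retrosynthetic overview**

1. Ring B (lactone, C1–O2) is cut first: target 21 comes from benzodioxinone 18, whose C3 alkoxide takes C1 with loss of acetone; the C6 methyl ether comes from the one free phenol of 17.
2. Ring A (C4a, C5, C6, C7, C8, C8a) carries oxygen on C6 and C8 and carbon on C4a and C8a, the alternating pattern of a folded pentaketide chain; it is cut at C4a–C8a back to the open-chain diketo-dioxinone 15.
3. 15 is cut at C4a–C5: Claisen acylation of the dianion of keto-dioxinone 13 with the (R)-β-silyloxy Weinreb amide 10.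
4. 10 comes from β-keto ester 6 (C3 set by Noyori hydrogenation), and 6 from acid chloride 1 (C7'–C8' by iron-catalysed Grignard acylation, C3–C4 by malonate homologation).
5. Order of ring formation: ring A in step 10, then ring B in step 12.

Key step: step 10

Remark: methyl 8-chloro-8-oxooctanoate and 2,2,6-trimethyl-4H-1,3-dioxin-4-one are taken as purchased materials. Isochroman-1-one numbering (C1, O2, C3, C4, C4a, C5 to C8, C8a; side chain C1' to C11') is used for the corresponding atoms of all intermediates.

**Route**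

Step 1
Reactants: 1 methyl 8-chloro-8-oxooctanoate
Product: 2 methyl 8-oxododecanoate
Conditions: n-BuMgCl, Fe(acac)3 (cat.), THF, −78 °C
Reagents that add atoms: n-butylmagnesium chloride, CCCC[Mg]Cl
Why: Iron-catalysed acylation of a Grignard reagent (Kumada-type ketone synthesis), in which the acid chloride couples at −78 °C far faster than the methyl ester or the product ketone is attacked, so the keto ester should form without over-addition.

Step 2
Reactants: 2 methyl 8-oxododecanoate
Product: 3 8-oxododecanoic acid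
Conditions: LiOH, THF/H2O, rt; then 1 M HCl to pH 3
Reagents that add atoms: lithium hydroxide, [Li+].[OH-]
Why: Ester saponification, to which the remote dialkyl ketone is indifferent at room temperature.

Step 3
Reactants: 3 8-oxododecanoic acid
Product: 6 methyl 3,10-dioxotetradecanoate, via acyl imidazolide 4 (not isolated), via acylmalonate half-acid 5 (not isolated)
Conditions: CDI, THF, rt; then KO2CCH2CO2Me, MgCl2, Et3N, MeCN, rt to 40 °C; 1 M HCl work-up
Reagents that add atoms: potassium methyl malonate, COC(=O)CC(=O)[O-].[K+]; 1,1'-carbonyldiimidazole, O=C(n1ccnc1)n1ccnc1 (imidazole ring of 4 only)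
Why: Masamune–Brooks homologation, in which the soft magnesium enolate of the malonate half-ester is C-acylated by the imidazolide and the adduct decarboxylates, while the unactivated ketone is left alone.

Step 4
Reactants: 6 methyl 3,10-dioxotetradecanoate
Product: 7 methyl (3R)-3-hydroxy-10-oxotetradecanoate
Conditions: RuCl2[(R)-BINAP] (cat.), H2 (50 bar), MeOH, 50 °C; then 1 M HCl, THF, rt (brief, returns any dimethyl ketal to the ketone)
Reagents that add atoms: none
Why: Noyori asymmetric hydrogenation, in which the β-keto ester chelates the BINAP–ruthenium hydride through both carbonyl oxygens and the (R)-ligand directs hydride to the face that gives the (3R)-carbinol, as for simple 3-oxoalkanoates, while the C10 ketone has no chelating neighbour and should not be reduced by this catalyst.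

Step 5
Reactants: 7 methyl (3R)-3-hydroxy-10-oxotetradecanoate
Product: 8 methyl (3R)-3-(tert-butyldimethylsilyloxy)-10-oxotetradecanoate
Conditions: TBSCl, imidazole, DMF, rt
Reagents that add atoms: tert-butyldimethylsilyl chloride, CC(C)(C)[Si](C)(C)Cl
Why: Standard imidazole-promoted silylation of a secondary alcohol, which caps the future C3 oxygen so that it cannot add to the polyketone chain later.

Step 6
Reactants: 8 methyl (3R)-3-(tert-butyldimethylsilyloxy)-10-oxotetradecanoate
Product: 9 methyl (3R)-3-(tert-butyldimethylsilyloxy)-9-(2-butyl-1,3-dioxolan-2-yl)nonanoate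
Conditions: (TMSOCH2)2, TMSOTf (cat.), CH2Cl2, −78 to −20 °C; pyridine, then aq. NaHCO3
Reagents that add atoms: 1,2-bis(trimethylsilyloxy)ethane, C[Si](C)(C)OCCO[Si](C)(C)C
Why: Noyori ketalisation under aprotic low-temperature conditions masks the future C7' ketone before the strongly basic coupling of step 9 without touching the silyl ether or the ester.

Step 7
Reactants: 9 methyl (3R)-3-(tert-butyldimethylsilyloxy)-9-(2-butyl-1,3-dioxolan-2-yl)nonanoate
Product: 10 (3R)-3-(tert-butyldimethylsilyloxy)-9-(2-butyl-1,3-dioxolan-2-yl)-N-methoxy-N-methylnonanamide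
Conditions: MeNHOMe·HCl, i-PrMgCl, THF, −20 to 0 °C; sat. aq. NH4Cl
Reagents that add atoms: N,O-dimethylhydroxylamine hydrochloride, CNOC.Cl
Why: Weinreb amide formation by aminolysis of the methyl ester with the chloromagnesium amide, a reaction that is routine for β-silyloxy esters and leaves the C3 centre untouched.

Step 8
Reactants: 11 2,2,6-trimethyl-4H-1,3-dioxin-4-one
Product: 13 2,2-dimethyl-6-(2-oxopropyl)-4H-1,3-dioxin-4-one, via lithium dienolate 12 (not isolated)
Conditions: LiN(SiMe3)2 (2 equiv), THF, −78 °C; AcCl, −78 °C; sat. aq. NH4Cl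
Reagents that add atoms: acetyl chloride, CC(=O)Cl; lithium hexamethyldisilazide, [Li+].C[Si](C)(C)[N-][Si](C)(C)C (lithium of 12 only)
Why: Vinylogous Claisen acylation, in which deprotonation of the C6 methyl group gives a dienolate that is acylated at its γ carbon, and the second equivalent of base stores the more acidic product as its enolate so that it is not acylated again.

Step 9
Reactants: 13 2,2-dimethyl-6-(2-oxopropyl)-4H-1,3-dioxin-4-one; 10 (3R)-3-(tert-butyldimethylsilyloxy)-9-(2-butyl-1,3-dioxolan-2-yl)-N-methoxy-N-methylnonanamide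
Product: 15 6-[(6R)-6-(tert-butyldimethylsilyloxy)-12-(2-butyl-1,3-dioxolan-2-yl)-2,4-dioxododecyl]-2,2-dimethyl-4H-1,3-dioxin-4-one, via dilithium dianion 14 (not isolated)
Conditions: 13 (2 equiv), LiN(i-Pr)2 (4 equiv), THF, −78 °C; then 10, −78 to −40 °C; sat. aq. NH4Cl
Reagents that add atoms: lithium diisopropylamide, CC(C)[N-]C(C)C.[Li+] (lithium of 14 only)
Why: Claisen-type acylation of a 1,3-dicarbonyl dianion, in which the terminal, last-formed carbanion of 14 adds to the Weinreb amide, whose chelated tetrahedral adduct resists a second addition and releases the C4a ketone only on quench, so the C4a–C5 bond forms without touching the (3R) centre.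

Step 10
Reactants: 15 6-[(6R)-6-(tert-butyldimethylsilyloxy)-12-(2-butyl-1,3-dioxolan-2-yl)-2,4-dioxododecyl]-2,2-dimethyl-4H-1,3-dioxin-4-one
Product: 17 5-[(2R)-2-(tert-butyldimethylsilyloxy)-8-(2-butyl-1,3-dioxolan-2-yl)octyl]-7-hydroxy-2,2-dimethyl-4H-1,3-benzodioxin-4-one, via aldol adduct 16 (not isolated)
Conditions: Et3N, CH2Cl2, rt, 4 Å molecular sieves
Reagents that add atoms: none
Why: Et3N removes a proton from C7, which lies between the dioxinone carbon C8 and the C6 ketone, and the resulting vinylogous dienolate carries its charge to the dioxinone α-carbon C8a; C8a adds to the C4a ketone, and aldol adduct 16 then loses water and tautomerises at C6 to the phenol, which makes the sequence irreversible. The closest known reaction type is the amine-mediated cyclisation and aromatisation of 6-(2,4-dioxoalkyl)-1,3-dioxin-4-ones to acetonide-protected resorcylates, the laboratory counterpart of polyketide aldol cyclisation. Ring A closes in a 6-(enolexo)-exo-trig mode, since the C8a=C1 enolate bond lies outside the new ring and the C4a carbonyl oxygen is exocyclic. No stereocentre is formed, and the (3R) centre, which carries only a silyl ether and no acidic hydrogen, should pass through unchanged. The selectivity needed is the C8a-to-C4a aldol over a C5-to-C1 Claisen closure, a pyranone closure through oxygen, or hemiketal formation from the C3 oxygen; it is secured because the dioxinone keeps C1 inert to acyl transfer below the temperature of ketene release, because only the C8a/C4a pairing gives a six-membered carbocycle, and because the C3 oxygen is capped as its silyl ether.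

Step 11
Reactants: 17 5-[(2R)-2-(tert-butyldimethylsilyloxy)-8-(2-butyl-1,3-dioxolan-2-yl)octyl]-7-hydroxy-2,2-dimethyl-4H-1,3-benzodioxin-4-one
Product: 18 5-[(2R)-2-(tert-butyldimethylsilyloxy)-8-(2-butyl-1,3-dioxolan-2-yl)octyl]-7-methoxy-2,2-dimethyl-4H-1,3-benzodioxin-4-one
Conditions: MeI, K2CO3, acetone, rt
Reagents that add atoms: iodomethane, CI
Why: Williamson etherification, regioselective by construction because O8 is held in the acetonide and the C6 hydroxyl is the only phenol present.

Step 12
Reactants: 18 5-[(2R)-2-(tert-butyldimethylsilyloxy)-8-(2-butyl-1,3-dioxolan-2-yl)octyl]-7-methoxy-2,2-dimethyl-4H-1,3-benzodioxin-4-one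
Product: 20 (3R)-3-[6-(2-butyl-1,3-dioxolan-2-yl)hexyl]-8-hydroxy-6-methoxy-3,4-dihydro-1H-isochromen-1-one, via C3 alkoxide 19 (not isolated)
Conditions: Bu4NF, THF, 0 °C to rt; sat. aq. NH4Cl
Reagents that add atoms: none
Why: Fluoride desilylation frees the C3 alkoxide, which undergoes intramolecular transesterification (6-exo-trig acyl substitution) at the benzodioxinone carbonyl C1, the expelled hemiketal oxyanion breaking down to acetone and the C8 phenoxide; the C3–O bond is never broken, so the (R) configuration should be retained.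

Step 13
Reactants: 20 (3R)-3-[6-(2-butyl-1,3-dioxolan-2-yl)hexyl]-8-hydroxy-6-methoxy-3,4-dihydro-1H-isochromen-1-one
Product: 21 (3R)-8-hydroxy-6-methoxy-3-(7-oxoundecyl)-3,4-dihydro-1H-isochromen-1-one
Conditions: 1 M HCl, THF, rt
Reagents that add atoms: water, O
Why: Acid-catalysed hydrolysis of the dioxolane, under which the δ-lactone, the aryl methyl ether, the chelated phenol and the C3 centre should all be stable.

**Compound list**

1 | methyl 8-chloro-8-oxooctanoate | COC(=O)CCCCCCC(=O)Cl | starting material
2 | methyl 8-oxododecanoate | CCCCC(=O)CCCCCCC(=O)OC | intermediate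
3 | 8-oxododecanoic acid | CCCCC(=O)CCCCCCC(=O)O | intermediate
4 | 1-(1H-imidazol-1-yl)dodecane-1,8-dione (acyl imidazolide) | CCCCC(=O)CCCCCCC(=O)n1ccnc1 | intermediate (not isolated)
5 | 2-(8-oxododecanoyl)malonic acid monomethyl ester (formed as its magnesium salt) | CCCCC(=O)CCCCCCC(=O)C(C(=O)O)C(=O)OC | intermediate (not isolated)
6 | methyl 3,10-dioxotetradecanoate | CCCCC(=O)CCCCCCC(=O)CC(=O)OC | intermediate
7 | methyl (3R)-3-hydroxy-10-oxotetradecanoate | COC(=O)C[C@H](O)CCCCCCC(=O)CCCC | intermediate
8 | methyl (3R)-3-(tert-butyldimethylsilyloxy)-10-oxotetradecanoate | COC(=O)C[C@H](O[Si](C)(C)C(C)(C)C)CCCCCCC(=O)CCCC | intermediate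
9 | methyl (3R)-3-(tert-butyldimethylsilyloxy)-9-(2-butyl-1,3-dioxolan-2-yl)nonanoate | COC(=O)C[C@H](O[Si](C)(C)C(C)(C)C)CCCCCCC1(CCCC)OCCO1 | intermediate
10 | (3R)-3-(tert-butyldimethylsilyloxy)-9-(2-butyl-1,3-dioxolan-2-yl)-N-methoxy-N-methylnonanamide | CON(C)C(=O)C[C@H](O[Si](C)(C)C(C)(C)C)CCCCCCC1(CCCC)OCCO1 | intermediate
11 | 2,2,6-trimethyl-4H-1,3-dioxin-4-one | CC1=CC(=O)OC(C)(C)O1 | starting material
12 | lithium dienolate of 11 | [Li+].C=C1C=C([O-])OC(C)(C)O1 | intermediate (not isolated)
13 | 2,2-dimethyl-6-(2-oxopropyl)-4H-1,3-dioxin-4-one | CC(=O)CC1=CC(=O)OC(C)(C)O1 | intermediate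
14 | dilithium dianion of 13 | [Li+].[Li+].C=C([O-])C=C1C=C([O-])OC(C)(C)O1 | intermediate (not isolated)
15 | 6-[(6R)-6-(tert-butyldimethylsilyloxy)-12-(2-butyl-1,3-dioxolan-2-yl)-2,4-dioxododecyl]-2,2-dimethyl-4H-1,3-dioxin-4-one | CC1(C)OC(=O)C=C(O1)CC(=O)CC(=O)C[C@H](O[Si](C)(C)C(C)(C)C)CCCCCCC2(CCCC)OCCO2 | intermediate (key-step precursor)
16 | cyclised aldol adduct (C4a carbinol, C8a–H, C7=C8 enone; new centres at C4a and C8a undefined) | CC1(C)OC(=O)C2C(=CC(=O)CC2(O)C[C@H](O[Si](C)(C)C(C)(C)C)CCCCCCC3(CCCC)OCCO3)O1 | intermediate (not isolated)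
17 | 5-[(2R)-2-(tert-butyldimethylsilyloxy)-8-(2-butyl-1,3-dioxolan-2-yl)octyl]-7-hydroxy-2,2-dimethyl-4H-1,3-benzodioxin-4-one | CC1(C)OC(=O)c2c(C[C@H](O[Si](C)(C)C(C)(C)C)CCCCCCC3(CCCC)OCCO3)cc(O)cc2O1 | intermediate (key-step product)
18 | 5-[(2R)-2-(tert-butyldimethylsilyloxy)-8-(2-butyl-1,3-dioxolan-2-yl)octyl]-7-methoxy-2,2-dimethyl-4H-1,3-benzodioxin-4-one | CC1(C)OC(=O)c2c(C[C@H](O[Si](C)(C)C(C)(C)C)CCCCCCC3(CCCC)OCCO3)cc(OC)cc2O1 | intermediate
19 | 5-[(2R)-8-(2-butyl-1,3-dioxolan-2-yl)-2-hydroxyoctyl]-7-methoxy-2,2-dimethyl-4H-1,3-benzodioxin-4-one (formed as its C3 alkoxide, drawn as the alcohol) | CC1(C)OC(=O)c2c(C[C@H](O)CCCCCCC3(CCCC)OCCO3)cc(OC)cc2O1 | intermediate (not isolated)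
20 | (3R)-3-[6-(2-butyl-1,3-dioxolan-2-yl)hexyl]-8-hydroxy-6-methoxy-3,4-dihydro-1H-isochromen-1-one | CCCCC1(CCCCCC[C@@H]2Cc3cc(OC)cc(O)c3C(=O)O2)OCCO1 | intermediate
21 | (3R)-8-hydroxy-6-methoxy-3-(7-oxoundecyl)-3,4-dihydro-1H-isochromen-1-one | CCCCC(=O)CCCCCC[C@@H]1Cc2cc(OC)cc(O)c2C(=O)O1 | target

**Summary**

Total step count: 13.
Longest linear sequence: 12 steps (steps 1 to 7, then 9 to 13); step 8 is a one-step side branch.

**Steps most likely to fail, with fallbacks**

Step 10 (key step). The weak amine base may not drive the fold to completion, or the cyclised aldol intermediate may fail to dehydrate and aromatise. The fallback moves the same C8a-to-C4a aldol to the ester series and sets out from 15. Heating 15 in toluene at 110 °C with methanol should expel acetone by retro-[4+2] fragmentation and trap the acylketene as methyl (9R)-9-(tert-butyldimethylsilyloxy)-15-(2-butyl-1,3-dioxolan-2-yl)-3,5,7-trioxopentadecanoate F1. Cs2CO3 in MeOH followed by acidification with AcOH should cyclise and dehydrate it to methyl 2-[(2R)-2-(tert-butyldimethylsilyloxy)-8-(2-butyl-1,3-dioxolan-2-yl)octyl]-4,6-dihydroxybenzoate F2. MeI with K2CO3 in acetone should methylate only the para hydroxyl, the ortho one being chelated to the ester, to give methyl 2-[(2R)-2-(tert-butyldimethylsilyloxy)-8-(2-butyl-1,3-dioxolan-2-yl)octyl]-6-hydroxy-4-methoxybenzoate F3. Aqueous HCl in MeOH/THF, then p-TsOH in warm toluene, should remove the silyl ether and the ketal and close the lactone with loss of methanol. The fallback comes back to the route at 21.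

Step 9. Proton transfer from the α-position of the amide, or β-elimination of the silyloxy group under the strongly basic dianion, may compete with C-acylation. The fallback replaces acylation by aldol addition and oxidation and sets out from 10. i-Bu2AlH in THF at −78 °C should reduce 10 to (3R)-3-(tert-butyldimethylsilyloxy)-9-(2-butyl-1,3-dioxolan-2-yl)nonanal F4. Dianion 14 (from 13 as in step 9) should add to this aldehyde at −78 °C faster than it enolises it, giving 6-[(6R)-6-(tert-butyldimethylsilyloxy)-12-(2-butyl-1,3-dioxolan-2-yl)-4-hydroxy-2-oxododecyl]-2,2-dimethyl-4H-1,3-dioxin-4-one F5 as a mixture at the new carbinol. Dess–Martin periodinane buffered with NaHCO3 in CH2Cl2 should oxidise the carbinol to the diketone. The fallback comes back to the route at 15.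

Step 12. Desilylation may occur without ring closure, or water in the fluoride reagent may hydrolyse the benzodioxinone instead of allowing acyl transfer to the C3 oxygen. The fallback separates deprotection from lactonisation and sets out from 18. Aqueous HCl in MeOH/THF should cleave the silyl ether and the dioxolane while the benzodioxinone survives, giving 5-[(2R)-2-hydroxy-9-oxotridecyl]-7-methoxy-2,2-dimethyl-4H-1,3-benzodioxin-4-one F6. NaH (1 equiv) in THF at 0 °C should then form the C3 alkoxide, which closes the lactone with loss of acetone. The fallback comes back to the route at 21.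

**Further compounds**

F1 | step 10 | methyl (9R)-9-(tert-butyldimethylsilyloxy)-15-(2-butyl-1,3-dioxolan-2-yl)-3,5,7-trioxopentadecanoate | COC(=O)CC(=O)CC(=O)CC(=O)C[C@H](O[Si](C)(C)C(C)(C)C)CCCCCCC1(CCCC)OCCO1
F2 | step 10 | methyl 2-[(2R)-2-(tert-butyldimethylsilyloxy)-8-(2-butyl-1,3-dioxolan-2-yl)octyl]-4,6-dihydroxybenzoate | COC(=O)c1c(O)cc(O)cc1C[C@H](O[Si](C)(C)C(C)(C)C)CCCCCCC2(CCCC)OCCO2
F3 | step 10 | methyl 2-[(2R)-2-(tert-butyldimethylsilyloxy)-8-(2-butyl-1,3-dioxolan-2-yl)octyl]-6-hydroxy-4-methoxybenzoate | COC(=O)c1c(O)cc(OC)cc1C[C@H](O[Si](C)(C)C(C)(C)C)CCCCCCC2(CCCC)OCCO2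
F4 | step 9 | (3R)-3-(tert-butyldimethylsilyloxy)-9-(2-butyl-1,3-dioxolan-2-yl)nonanal | O=CC[C@H](O[Si](C)(C)C(C)(C)C)CCCCCCC1(CCCC)OCCO1
F5 | step 9 | 6-[(6R)-6-(tert-butyldimethylsilyloxy)-12-(2-butyl-1,3-dioxolan-2-yl)-4-hydroxy-2-oxododecyl]-2,2-dimethyl-4H-1,3-dioxin-4-one | CC1(C)OC(=O)C=C(O1)CC(=O)CC(O)C[C@H](O[Si](C)(C)C(C)(C)C)CCCCCCC2(CCCC)OCCO2
F6 | step 12 | 5-[(2R)-2-hydroxy-9-oxotridecyl]-7-methoxy-2,2-dimethyl-4H-1,3-benzodioxin-4-one | CC1(C)OC(=O)c2c(C[C@H](O)CCCCCCC(=O)CCCC)cc(OC)cc2O1
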